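The ratio of reagent to solid substrate stood at 1.50 in gamma, 3.00 in beta and 6.00 in theta. These were the flasks and the earlier runs.

the same everywhere: solid substrate 0.50 mM

|  | reagent | remark | time |
|---|---|---|---|
| Saturday's | 2 equiv | run made earlier |  |
| Tuesday's | 7 equiv | run made earlier |  |
| gamma | 1.50 equiv |  | 2.5 min |
| beta | 3.00 equiv |  | 2.5 min |
| theta | 6.00 equiv |  | 2.5 min |

- Saturday's (time / s: target / %, solid substrate / %): 10.0: 9.5, 80.0; 20.0: 23.9, 63.1; 30.0: 39.6, 45.1; 40.0: 52.8, 29.6; 50.0: 66.9, 14.3; 60.0: 77.5, 0.6; 80.0: 90.6, 0.1
- Tuesday's (time / s: target / %, solid substrate / %): 10.0: 17.3, 78.7; 12.0: 21.3, 73.6; 20.0: 37.4, 57.0; 30.0: 58.3, 36.7; 50.0: 97.5, 0; 60.0: 100.8, 0.4; 80.0: 100.3, 0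

(standard deviation of a reading: 0.5 percentage points)

- as a solid, counted per litre of solution: solid substrate
- the analysis behind the earlier runs scatters by 0.5 percentage points, standard deviation
- what may be going on: solid substrate <-> dissolved substrate; dissolved substrate + reagent -> target; reagent -> side product
- at the start none of the solid substrate is in solution
- a step back or a flat step of under half a point counts as no turn
- "hardly changes" means that all values lie within two and a half points (for a concentration: within two and a half percent of the largest)

* amount of target at the end, in percent of the solid substrate charged for gamma, beta, theta, in this order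
* the course of these numbers from the first flask to the last (rises, then falls / falls all the way / falls, then rises / hardly changes / rises all the way)

I kept the books on the reagent. Each target takes one reagent, and each side product takes one. So I worked with what a full yield leaves over. In gamma 33.3 % of the reagent charge, the spare share s, is what one reagent per solid substrate charged does not claim. Beta had s = 66.7 %, and theta had s = 83.3 %. Target falls short of the solid substrate charged once side product has taken more than s of the reagent charge.

Saturday's run gave a first ledger, with s = 50.0 %. At 80.0 s its target reading stood for 45.3 % of the reagent charge, and the substrate not read as target stood for 4.70 %. Tuesday's target read 100.8 % at 60.0 s and 100.3 % at 80.0 s, so I booked no loss of target. I expected gamma, with the smallest s, to be the flask at risk.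

The forecast gave 94 %, 99.7 % and 100 %, a row that rises all the way. Of gamma it said “Reagent then runs low”.

The flasks gave 91.5 %, 100 % and 100 %, a row that rises all the way.

    solid substrate ⇌ dissolved substrate, rate k1*(cs1 - [dissolved substrate]) while solid is left; crystals form when [dissolved substrate] > cs1 (solubility = 0.270 mM, k = 0.0427 /s)
    dissolved substrate + reagent → target (k = 144 /M/s)
    reagent → side product (k = 0.00630 /s)

In gamma the solid substrate stood at 0 % by 1.25 min, with 22.6 % dissolved, and after that both reagent steps ran on. At 2.50 min the gamma ledger held 61.0 % of the reagent in target, 32.3 % in side product and 6.7 % unused. By 25.0 min side product in gamma had taken 36.2 %, above s. Reagent, the limiting reagent of gamma, stood there at 0 %, with target at 95.6 % and 4.36 % still dissolved. In beta at 25.0 min side product had taken 66.7 %, about its s, and target stood at >99.9 %.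

(All runs are calculated for substances that don't exist.)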